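All runs are simulated on assumed constants; noise was put on by code.

The closed, stirred vessel held E, G and Q at constant volume and temperature, and I had two earlier runs to reason from.

| flask | E | G | Q | remark | time |
|---|---|---|---|---|---|
| violet | 0.50 M | 0.35 equiv | 1 equiv | run made earlier |  |
| red | 0.50 M | 1 equiv | 1 equiv | run made earlier |  |
| west | 0.50 M | 0.600 equiv | 1.00 equiv |  | 40 h |
| south | 0.50 M | 1.20 equiv | 1.00 equiv |  | 40 h |

| run | time / h | E / % | J / % | Z / % |
|---|---|---|---|---|
| violet | 4.00 | 89.8 | 7.9 | 0.4 |
| violet | 8.00 | 84.7 | 12.2 | 2.8 |
| violet | 12.0 | 80.6 | 13.6 | 6.1 |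
| violet | 15.0 | 77.2 | 14.2 | 7.7 |
| violet | 20.0 | 74.7 | 13.5 | 12.5 |
| red | 1.50 | 89.3 | 10.4 | 0.7 |
| red | 3.00 | 80.1 | 18.5 | 1.8 |
| red | 6.00 | 67.8 | 26.8 | 5.4 |
| red | 10.0 | 55.9 | 33.3 | 11.5 |
| red | 20.0 | 38.5 | 32.0 | 27.9 |

(readings scatter by 0.5 percentage points)

* which of these there is most of at the end, counted by the E in it, west (E / Z / J)
* which of these there is most of at the end, counted by the E in it, south (E / Z / J)
* the largest of these amounts at the end, in percent of the E charged, west
* the largest of these amounts at the end, in percent of the E charged, south



1. The bench rule for a limiting reagent took G as going one for one with E, so in west, with 0.600 equiv of G, it put the floor for E at 40.0% of the charge, while south, with 1.20 equiv, had no floor by this rule.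

2. That rule carries no time, so I went to the red run, where E and G were charged equally, and took as my clock the rise per hour in the inverse of the fraction of E left, 0.0799 h⁻¹.

3. With g the equivalents of G, the ratio of G left to E left moves by the exponential of clock times time times (g minus one), and I gave Q no part in this. For the violet run at 20.0 h, this gave E at 74.2%, against a reading of 74.7%.

4. The border of the bench rule is clock times time times the shortfall of G, which was 1.28 for west, so I put E in west at 48.0%, above the floor, and E in south at 15.7%.

5. I then followed one molecule past the fork at J. The last interval of the red run gave J going to Z at 0.0502 h⁻¹, and a molecule leaving E about 12.5 h in had a chance of 74.8% of reaching Z.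

6. So I reckoned Z in west at 38.9% and J at 13.1%, with E largest, and Z in south at 63.1% and J at 21.2%, with Z largest.

The forecast named E at 48% for west and Z at 59% for south, its south range “depending on Q depletion”, and my Z for south stood above it.

The flask gave E at 48.8% in west and Z at 62.2% in south.

    E + G → J (k = 0.00272 M⁻¹ min⁻¹)
    Q + G → D (k = 8.10 × 10⁻⁵ M⁻¹ min⁻¹)
    J → Z (k = 8.50 × 10⁻⁴ min⁻¹)
    2 Q → X (k = 5.14 × 10⁻⁴ M⁻¹ min⁻¹)

The clock of 0.0799 h⁻¹ had put E in west at 48.0%, and west held 48.8%. The neighbouring flask was south with 0.300 equiv of G, so its floor for E stood at 70.0% and its border number at 2.24. The clock and the fork gave E 72.3%, Z 20.7% and J 6.98%. That neighbouring flask held E 72.8%, Z 20.1% and J 7.16%, so its largest was E, not Z as in south. With the other charges and the time as in south, Z and E held the same share at 0.693 equiv of G.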